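**Retrosynthetic overview**

- The target is (2S)-5,7,3',4'-tetrahydroxy-8,5'-diprenylflavanone. The plan rests on C4 of ring C being a carbonyl carbon bonded to C4a of ring A and to C3, whose neighbour C2 carries ring B and O1. Ring C is therefore cut at C4a–C4, C4–C3 and O1–C2 into a ring A iodophenol, carbon monoxide and a ring B arylacetylene.
- Rings A and B are bought as arenes. Ring C is the only ring formed, as the flat flavone with both prenyl groups and all four oxygens (as MOM ethers) already in place. C2 is made stereogenic afterwards by enantioselective copper hydride 1,4-reduction of C2=C3, and the MOM groups are removed last.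
- Ring A piece: phloroglucinol → bis-MOM phenol → O-carbamate → two carbamate-directed ortho-lithiations (prenyl, then iodine) → hydrolysis. The only free OH then lies between iodine and prenyl, which fixes the 8-prenyl pattern.
- Ring B piece: 3-bromo-4,5-dihydroxybenzaldehyde → bis-MOM ether → Stille prenylation → Ohira–Bestmann alkyne.

Key step: step 9

Remark: 3-bromo-4,5-dihydroxybenzaldehyde (10) is taken as a catalogue compound, and (S)-DTBM-SEGPHOS is assumed to direct hydride to the Re face of C2 in step 10; the sense would be checked on a small scale and the (R)-ligand used if it is the reverse.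

**Route**

Step 1
Reactants: 1 phloroglucinol
Product: 2 3,5-bis(methoxymethoxy)phenol
Conditions: MOMCl (2.0 equiv), i-Pr2NEt, DMF, 0 °C → rt
Reagents that add atoms: chloromethyl methyl ether (MOMCl), COCCl
Why: Base-mediated O-alkylation (MOM ether formation) of three equivalent phenols is statistical, so limiting MOMCl to two equivalents should give the bis-ether as the main product, separable from the mono- and tris-ethers, of which the mono-ether can be recycled.

Step 2
Reactants: 2 3,5-bis(methoxymethoxy)phenol
Product: 3 3,5-bis(methoxymethoxy)phenyl N,N-diethylcarbamate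
Conditions: NaH, Et2NCOCl, THF, 0 °C → rt
Reagents that add atoms: N,N-diethylcarbamoyl chloride, CCN(CC)C(Cl)=O
Why: O-Carbamoylation of the sodium phenoxide puts the strongest of the three oxygen directing groups on the oxygen that is to become O1.

Step 3
Reactants: 3 3,5-bis(methoxymethoxy)phenyl N,N-diethylcarbamate; 4 prenyl bromide
Product: 6 3,5-bis(methoxymethoxy)-2-(3-methylbut-2-en-1-yl)phenyl N,N-diethylcarbamate, via 2-lithio carbamate 5 (not isolated)
Conditions: s-BuLi, TMEDA, THF, −78 °C; then 4, CuI (10 mol %), −78 → −20 °C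
Reagents that add atoms: none
Why: Directed ortho-metalation, in which the O-carbamate outranks OMOM and the C–H between carbamate and OMOM is doubly activated, so that lithiation at −78 °C (cold enough to hold back the anionic ortho-Fries shift) and copper-assisted SN2 allylation at the primary carbon of prenyl bromide should give the linear prenyl arene.

Step 4
Reactants: 6 3,5-bis(methoxymethoxy)-2-(3-methylbut-2-en-1-yl)phenyl N,N-diethylcarbamate
Product: 8 2-iodo-3,5-bis(methoxymethoxy)-6-(3-methylbut-2-en-1-yl)phenyl N,N-diethylcarbamate, via 6-lithio carbamate 7 (not isolated)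
Conditions: s-BuLi, TMEDA, THF, −78 °C; then I2, THF, −78 °C
Reagents that add atoms: iodine, II
Why: A second carbamate-directed ortho-metalation at the remaining C–H between carbamate and OMOM (expected to be kinetically preferred at −78 °C over the C–H between the two MOM ethers and over the benzylic–allylic CH2) is followed by iodinolysis of the aryllithium, which is far faster than any reaction of iodine with the prenyl alkene at this temperature.

Step 5
Reactants: 8 2-iodo-3,5-bis(methoxymethoxy)-6-(3-methylbut-2-en-1-yl)phenyl N,N-diethylcarbamate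
Product: 9 2-iodo-3,5-bis(methoxymethoxy)-6-(3-methylbut-2-en-1-yl)phenol
Conditions: NaOH (aq.), EtOH, reflux; then NH4Cl (aq.)
Reagents that add atoms: none
Why: Basic hydrolysis of the aryl carbamate (addition–elimination at the carbonyl, then loss of CO2 from the carbamate salt) frees only the oxygen flanked by iodine and prenyl, and although the two ortho substituents will slow it, the MOM ethers, the aryl iodide and the prenyl alkene are inert to hydroxide.

Step 6
Reactants: 10 3-bromo-4,5-dihydroxybenzaldehyde
Product: 11 3-bromo-4,5-bis(methoxymethoxy)benzaldehyde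
Conditions: MOMCl, i-Pr2NEt, CH2Cl2, 0 °C → rt
Reagents that add atoms: chloromethyl methyl ether (MOMCl), COCCl
Why: MOM ether formation on both catechol oxygens under amine base leaves the aldehyde and the aryl bromide untouched.

Step 7
Reactants: 11 3-bromo-4,5-bis(methoxymethoxy)benzaldehyde
Product: 12 3,4-bis(methoxymethoxy)-5-(3-methylbut-2-en-1-yl)benzaldehyde
Conditions: Bu3SnCH2CH=CMe2, Pd(PPh3)4 (5 mol %), DMF, 100 °C
Reagents that add atoms: tributyl(3-methylbut-2-en-1-yl)stannane, CC(C)=CC[Sn](CCCC)(CCCC)CCCC
Why: Stille cross-coupling, in which oxidative addition of the aryl bromide to zerovalent palladium, allyl transfer from tin and reductive elimination through the less hindered CH2 terminus of the prenyl–palladium species should give the linear prenyl arene under neutral conditions that spare the aldehyde and the MOM ethers.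

Step 8
Reactants: 12 3,4-bis(methoxymethoxy)-5-(3-methylbut-2-en-1-yl)benzaldehyde
Product: 14 5-ethynyl-1,2-bis(methoxymethoxy)-3-(3-methylbut-2-en-1-yl)benzene, via diazoalkene 13 (not isolated)
Conditions: dimethyl (1-diazo-2-oxopropyl)phosphonate, K2CO3, MeOH, 0 °C → rt
Reagents that add atoms: dimethyl (1-diazo-2-oxopropyl)phosphonate, COP(=O)(OC)C(=[N+]=[N-])C(C)=O
Why: Seyferth–Gilbert homologation in the Ohira–Bestmann form, in which methanolysis of the reagent gives the diazomethylphosphonate anion, olefination of the non-enolisable aldehyde gives diazoalkene 13, and loss of N2 with 1,2-hydrogen shift gives the terminal alkyne under conditions mild enough for MOM and prenyl groups.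

Step 9
Reactants: 9 2-iodo-3,5-bis(methoxymethoxy)-6-(3-methylbut-2-en-1-yl)phenol; 14 5-ethynyl-1,2-bis(methoxymethoxy)-3-(3-methylbut-2-en-1-yl)benzene; 15 carbon monoxide
Product: 18 5,7,3',4'-tetrakis(methoxymethoxy)-8,5'-diprenylflavone, via hydroxyaryl ynone 16 (not isolated), via enaminone 17 (not isolated)
Conditions: PdCl2(dppf) (5 mol %), CO (20 bar), Et2NH, 120 °C
Reagents that add atoms: none
Why: Zerovalent palladium (formed from PdCl2(dppf) under CO and amine) inserts into the C4a–I bond of 9, CO insertion gives the aroyl–palladium species, and the amine-deprotonated alkyne terminus of 14 is transferred to palladium and reductively eliminated to give hydroxyaryl ynone 16, which forms C4a–C4 and C4–C3. Et2NH then adds to the β-carbon of the ynone to give enaminone 17, and the free phenol oxygen attacks that same carbon (C2) in a 6-endo-trig addition–elimination that expels Et2NH and closes ring C through O1–C2. The closest known reaction is the palladium-catalysed carbonylative Sonogashira coupling–cyclisation of 2-iodophenols with terminal alkynes to flavones in a secondary amine. No stereocentre is formed. Three selectivities are needed: carbonylative over direct coupling, secured by CO pressure and the absence of copper; 6-endo over 5-exo (aurone) closure, secured by the enaminone, whose β-carbon is the only electrophilic site left; and closure onto the oxygen next to the prenyl group, secured because that is the only free phenol, the other oxygen ortho to C4a being a MOM ether. The doubly ortho-substituted, electron-rich iodide is expected to add slowly, which is why a chelating ferrocenyl bisphosphine and 120 °C are chosen.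

Step 10
Reactants: 18 5,7,3',4'-tetrakis(methoxymethoxy)-8,5'-diprenylflavone
Product: 19 (2S)-5,7,3',4'-tetrakis(methoxymethoxy)-8,5'-diprenylflavanone
Conditions: Cu(OAc)2·H2O (5 mol %), (S)-DTBM-SEGPHOS (5.5 mol %), (EtO)2MeSiH, t-BuOH, toluene, 0 °C
Reagents that add atoms: none
Why: Copper hydride-catalysed asymmetric conjugate reduction of a chromone, in which the ligated monovalent copper hydride formed from Cu(OAc)2 and the silane adds hydride to C2 of the vinylogous ester with the chiral bisphosphine selecting the Re face so that C2 becomes (S), and t-BuOH protonates the copper enolate at C3 at once, which turns the catalyst over and limits retro-oxa-Michael opening, while the isolated trisubstituted prenyl alkenes and the MOM ethers are not touched.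

Step 11
Reactants: 19 (2S)-5,7,3',4'-tetrakis(methoxymethoxy)-8,5'-diprenylflavanone
Product: 20 (2S)-5,7,3',4'-tetrahydroxy-8,5'-diprenylflavanone
Conditions: HCl (3 M aq.), MeOH, 40 °C
Reagents that add atoms: none
Why: Acid-catalysed acetal exchange of the four aryl MOM ethers with methanol (MOM deprotection) does not involve C2, acid (unlike base) does not open ring C by E1cB, and the low temperature should keep the prenyl groups from cyclising onto the neighbouring phenols.

**Compound list**

1 | phloroglucinol | Oc1cc(O)cc(O)c1 | starting material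
2 | 3,5-bis(methoxymethoxy)phenol | COCOc1cc(O)cc(OCOC)c1 | intermediate
3 | 3,5-bis(methoxymethoxy)phenyl N,N-diethylcarbamate | CCN(CC)C(=O)Oc1cc(OCOC)cc(OCOC)c1 | intermediate
4 | prenyl bromide (1-bromo-3-methylbut-2-ene) | CC(C)=CCBr | starting material
5 | 2-lithio-3,5-bis(methoxymethoxy)phenyl N,N-diethylcarbamate (not isolated) | CCN(CC)C(=O)Oc1cc(OCOC)cc(OCOC)c1[Li] | intermediate
6 | 3,5-bis(methoxymethoxy)-2-(3-methylbut-2-en-1-yl)phenyl N,N-diethylcarbamate | CCN(CC)C(=O)Oc1cc(OCOC)cc(OCOC)c1CC=C(C)C | intermediate
7 | 2-lithio-3,5-bis(methoxymethoxy)-6-(3-methylbut-2-en-1-yl)phenyl N,N-diethylcarbamate (not isolated) | CCN(CC)C(=O)Oc1c([Li])c(OCOC)cc(OCOC)c1CC=C(C)C | intermediate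
8 | 2-iodo-3,5-bis(methoxymethoxy)-6-(3-methylbut-2-en-1-yl)phenyl N,N-diethylcarbamate | CCN(CC)C(=O)Oc1c(I)c(OCOC)cc(OCOC)c1CC=C(C)C | intermediate
9 | 2-iodo-3,5-bis(methoxymethoxy)-6-(3-methylbut-2-en-1-yl)phenol | Oc1c(I)c(OCOC)cc(OCOC)c1CC=C(C)C | intermediate
10 | 3-bromo-4,5-dihydroxybenzaldehyde | O=Cc1cc(O)c(O)c(Br)c1 | starting material
11 | 3-bromo-4,5-bis(methoxymethoxy)benzaldehyde | O=Cc1cc(OCOC)c(OCOC)c(Br)c1 | intermediate
12 | 3,4-bis(methoxymethoxy)-5-(3-methylbut-2-en-1-yl)benzaldehyde | O=Cc1cc(OCOC)c(OCOC)c(CC=C(C)C)c1 | intermediate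
13 | 5-(2-diazoethenyl)-1,2-bis(methoxymethoxy)-3-(3-methylbut-2-en-1-yl)benzene (not isolated) | [N-]=[N+]=C=Cc1cc(OCOC)c(OCOC)c(CC=C(C)C)c1 | intermediate
14 | 5-ethynyl-1,2-bis(methoxymethoxy)-3-(3-methylbut-2-en-1-yl)benzene | C#Cc1cc(CC=C(C)C)c(OCOC)c(OCOC)c1 | intermediate
15 | carbon monoxide | [C-]#[O+] | starting material
16 | 1-[2-hydroxy-4,6-bis(methoxymethoxy)-3-prenylphenyl]-3-[3,4-bis(methoxymethoxy)-5-prenylphenyl]prop-2-yn-1-one (not isolated) | O=C(C#Cc1cc(CC=C(C)C)c(OCOC)c(OCOC)c1)c1c(O)c(CC=C(C)C)c(OCOC)cc1OCOC | intermediate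
17 | (E)-3-(diethylamino)-1-[2-hydroxy-4,6-bis(methoxymethoxy)-3-prenylphenyl]-3-[3,4-bis(methoxymethoxy)-5-prenylphenyl]prop-2-en-1-one (not isolated) | CCN(CC)/C(=C/C(=O)c1c(O)c(CC=C(C)C)c(OCOC)cc1OCOC)c1cc(CC=C(C)C)c(OCOC)c(OCOC)c1 | intermediate
18 | 5,7,3',4'-tetrakis(methoxymethoxy)-8,5'-diprenylflavone | CC(C)=CCc1cc(-c2cc(=O)c3c(OCOC)cc(OCOC)c(CC=C(C)C)c3o2)cc(OCOC)c1OCOC | intermediate
19 | (2S)-5,7,3',4'-tetrakis(methoxymethoxy)-8,5'-diprenylflavanone | CC(C)=CCc1cc([C@@H]2CC(=O)c3c(OCOC)cc(OCOC)c(CC=C(C)C)c3O2)cc(OCOC)c1OCOC | intermediate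
20 | (2S)-5,7,3',4'-tetrahydroxy-8,5'-diprenylflavanone | CC(C)=CCc1cc([C@@H]2CC(=O)c3c(O)cc(O)c(CC=C(C)C)c3O2)cc(O)c1O | target

**Totals**

Total step count: 11.
Longest linear sequence: 8 steps (steps 1–5, then 9, 10 and 11); the ring B branch is 3 steps (6–8) before the union.

**Steps most likely to fail, with fallbacks**

Step 9. Oxidative addition at the doubly ortho-substituted, electron-rich C–I bond may be slow, so that direct (CO-free) alkynylation, aminocarbonylation of the aroyl–palladium species by Et2NH, or 5-exo closure to the aurone takes over. The fallback avoids palladium and CO and builds the ynone by polar acylation; it sets out from 9 and 14 and comes back at 18. Alkyne 14 is deprotonated (n-BuLi, THF, −78 °C) and acylated with N-methoxy-N-methylcarbamoyl chloride to give N-methoxy-N-methyl-3-[3,4-bis(methoxymethoxy)-5-prenylphenyl]prop-2-ynamide F1. Iodophenol 9 is turned into its magnesium phenoxide (MeMgCl, LiCl, THF, −20 °C), iodine–magnesium exchange with i-PrMgCl follows, and the aryl Grignard reagent adds to F1 to give, after work-up, hydroxyaryl ynone 16, which is isolated this time. Et2NH in EtOH at rt then takes 16 through enaminone 17 to flavone 18.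

Step 10. Hydride transfer to the tetra-oxygenated 2-aryl vinylogous ester may be sluggish, the facial selectivity may be poor, or the copper enolate may open by retro-oxa-Michael reaction and erode the enantiomeric purity. The fallback separates reduction from stereocontrol; it sets out from 18 and comes back at 19. Unselective 1,4-reduction with LiBH(s-Bu)3 (THF, −78 °C, AcOH quench) gives racemic 5,7,3',4'-tetrakis(methoxymethoxy)-8,5'-diprenylflavanone F2. Kinetic resolution by asymmetric transfer hydrogenation (RuCl(p-cymene)[(R,R)-TsDPEN], HCO2H/Et3N, EtOAc, rt) should reduce the (2R)-ketone to the cis alcohol (2R,4R)-5,7,3',4'-tetrakis(methoxymethoxy)-8,5'-diprenylflavan-4-ol F3 and leave (2S)-19, which is separated by chromatography.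

Step 4. Deprotonation may occur at the benzylic–allylic CH2 of the prenyl group or between the two MOM ethers, not at the carbon next to the carbamate. The fallback reverses the order of the two ortho substituents and brings in prenyl by sigmatropic shift, so that no prenyl group is present during lithiation; it sets out from 3 and comes back at 9. Lithiation of 3 (s-BuLi, TMEDA, THF, −78 °C, through 5) and quench with I2 gives 2-iodo-3,5-bis(methoxymethoxy)phenyl N,N-diethylcarbamate F4. Hydrolysis (NaOH, EtOH, reflux) gives 2-iodo-3,5-bis(methoxymethoxy)phenol F5. O-Alkylation with 3-chloro-3-methylbut-1-yne (DBU, CuCl2 cat., MeCN, 0 °C) gives the 1,1-dimethylpropargyl ether 2-iodo-1,5-bis(methoxymethoxy)-3-[(2-methylbut-3-yn-2-yl)oxy]benzene F6. Semi-hydrogenation (H2, Pd/CaCO3 poisoned with Pb(OAc)2, quinoline, EtOAc) gives the 1,1-dimethylallyl ether 2-iodo-1,5-bis(methoxymethoxy)-3-[(2-methylbut-3-en-2-yl)oxy]benzene F7. Aromatic Claisen rearrangement (N,N-diethylaniline, 130 °C) moves the allyl unit with inversion to the only free ortho carbon and delivers 9.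

**Further compounds**

F1 | step 9 | N-methoxy-N-methyl-3-[3,4-bis(methoxymethoxy)-5-(3-methylbut-2-en-1-yl)phenyl]prop-2-ynamide | CON(C)C(=O)C#Cc1cc(CC=C(C)C)c(OCOC)c(OCOC)c1
F2 | step 10 | racemic 5,7,3',4'-tetrakis(methoxymethoxy)-8,5'-diprenylflavanone | CC(C)=CCc1cc(C2CC(=O)c3c(OCOC)cc(OCOC)c(CC=C(C)C)c3O2)cc(OCOC)c1OCOC
F3 | step 10 | (2R,4R)-5,7,3',4'-tetrakis(methoxymethoxy)-8,5'-diprenylflavan-4-ol | CC(C)=CCc1cc([C@H]2C[C@@H](O)c3c(OCOC)cc(OCOC)c(CC=C(C)C)c3O2)cc(OCOC)c1OCOC
F4 | step 4 | 2-iodo-3,5-bis(methoxymethoxy)phenyl N,N-diethylcarbamate | CCN(CC)C(=O)Oc1cc(OCOC)cc(OCOC)c1I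
F5 | step 4 | 2-iodo-3,5-bis(methoxymethoxy)phenol | Oc1cc(OCOC)cc(OCOC)c1I
F6 | step 4 | 2-iodo-1,5-bis(methoxymethoxy)-3-[(2-methylbut-3-yn-2-yl)oxy]benzene | C#CC(C)(C)Oc1cc(OCOC)cc(OCOC)c1I
F7 | step 4 | 2-iodo-1,5-bis(methoxymethoxy)-3-[(2-methylbut-3-en-2-yl)oxy]benzene | C=CC(C)(C)Oc1cc(OCOC)cc(OCOC)c1I
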